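## Plan

1. Retrosynthesis: cut the C6–O ester bond (orsellinate), then the O2–C3 bond of ring B (6-endo oxa-Michael of the C1 alcohol onto an ynenone), the C4a–C4 bond (Sonogashira), the C8a–C1 bond (Morita–Baylis–Hillman), and last the C6–O and C7–O bonds of ring A, which lead back to benzoic acid.
2. Enabling feature: ring A (C4a–C5–C6–C7–C8–C8a) carries a cis pair of C–O bonds at C6 (secondary) and C7 (tertiary, bearing one extra carbon). This is the ipso,ortho cis-diol pattern of a dearomatised benzoate whose carboxyl carbon ends up as the C7 methyl.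
3. Forward: benzoic acid → enzymatic cis-diol → CO2H reduced to CH3 → singlet oxygen oxygenates C5/C8, C5 is deoxygenated and C8 becomes the enone carbonyl → C1 by hydroxymethylation at C8a and a triflate at C4a through the 1,3-diketone → alkyne coupling, esterification, ring B closed last.
4. Stereochemistry: C6 and C7 come from the dioxygenase and their C–O bonds are never broken afterwards; the oxirane comes from a Sharpless epoxidation of (E)-crotyl alcohol with the D-(−)-tartrate ligand; the target has no other stereocentre.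

Key step: step 1

Remark: atom labels C1–C8a are those of the isochromene skeleton of the target (ring A = carbocycle, ring B = pyran, oxirane carbons C1′/C2′) and are carried back to every intermediate; the benzoate-oxidising mutant strain is assumed to be available from a culture collection.

## Route

Step 1
Reactants: 1 benzoic acid
Product: 2 (1S,2R)-1,2-dihydroxycyclohexa-3,5-diene-1-carboxylic acid
Conditions: Cupriavidus necator B9 whole cells (benzoate 1,2-dioxygenase active, cis-diol dehydrogenase inactive), sodium benzoate fed in portions, fructose, mineral salts medium, air, pH 7, 30 °C; cell-free broth acidified to pH 3, EtOAc extraction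
Reagents that add atoms: dioxygen, O=O
Why: Benzoate 1,2-dioxygenase is a Rieske-type non-heme iron oxygenase in which the divalent iron centre, fed with two electrons from NADH through the reductase and the iron–sulfur cluster, binds O2 side-on and hands both of its atoms to the C1–C2 edge of the bound benzoate from one face, so the two new C–O bonds can only be cis. The closest known reaction type is the arene cis-dihydroxylation carried out by ring-hydroxylating dioxygenases such as toluene dioxygenase, here in the ipso,ortho mode that opens benzoate catabolism. No ring is closed; the benzene ring is dearomatised to a cyclohexa-3,5-diene that keeps the two double bonds needed later. Both new stereocentres (C1 S and C2 R, the future C7 and C6) are set by the active site, which anchors the carboxylate and exposes a single face of the ipso/ortho edge to the iron-bound oxygen. The step needs ipso,ortho regioselectivity, one enantiomer and a halt at the diol stage: the first two are secured because benzoate is the native substrate of the enzyme, the last because the mutant lacks a working cis-diol dehydrogenase, so 2 is excreted instead of being decarboxylated to catechol.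

Step 2
Reactants: 2 (1S,2R)-1,2-dihydroxycyclohexa-3,5-diene-1-carboxylic acid
Product: 3 (3aS,7aR)-2,2-dimethyl-3a,7a-dihydro-1,3-benzodioxole-3a-carboxylic acid (acetonide of 2)
Conditions: 2,2-dimethoxypropane, TsOH·H2O (cat.), acetone, 0 °C; Et3N quench
Reagents that add atoms: 2,2-dimethoxypropane, COC(C)(C)OC
Why: Acid-catalysed ketal exchange (acetonide formation) on a cis-1,2-diol should give the cis-fused dioxolane quickly at 0 °C, masking the allylic hydroxyls whose loss would otherwise rearomatise the ring and leaving both stereocentres untouched.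

Step 3
Reactants: 3 (3aS,7aR)-2,2-dimethyl-3a,7a-dihydro-1,3-benzodioxole-3a-carboxylic acid
Product: 4 [(3aR,7aR)-2,2-dimethyl-3a,7a-dihydro-1,3-benzodioxol-3a-yl]methanol
Conditions: LiAlH4, THF, 0 °C to reflux; Fieser work-up
Reagents that add atoms: none
Why: LiAlH4 reduction of a carboxylic acid to the primary alcohol, to which the unconjugated diene and the ketal are inert; the quaternary centre is not touched (its descriptor changes only because CH2OH ranks below C7a).

Step 4
Reactants: 4 [(3aR,7aR)-2,2-dimethyl-3a,7a-dihydro-1,3-benzodioxol-3a-yl]methanol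
Product: 5 [(3aR,7aR)-2,2-dimethyl-3a,7a-dihydro-1,3-benzodioxol-3a-yl]methyl methanesulfonate
Conditions: MsCl, Et3N, CH2Cl2, 0 °C
Reagents that add atoms: methanesulfonyl chloride, CS(=O)(=O)Cl
Why: O-sulfonylation (mesylation) of a primary alcohol, which cannot be followed by elimination because the neighbouring carbon carries no hydrogen.

Step 5
Reactants: 5 [(3aR,7aR)-2,2-dimethyl-3a,7a-dihydro-1,3-benzodioxol-3a-yl]methyl methanesulfonate
Product: 6 (3aS,7aR)-2,2,3a-trimethyl-3a,7a-dihydro-1,3-benzodioxole
Conditions: LiEt3BH (3 equiv), THF, 0 °C to reflux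
Reagents that add atoms: none
Why: SN2 hydride displacement of a neopentyl-type sulfonate by LiEt3BH, the hydride donor of choice for hindered primary sulfonates, should turn the former carboxyl carbon into the C7 methyl group without radical intermediates that could rearrange through the diene.

Step 6
Reactants: 6 (3aS,7aR)-2,2,3a-trimethyl-3a,7a-dihydro-1,3-benzodioxole
Product: 8 (3aS,4R,7S,7aR)-2,2,3a-trimethyl-3a,4,7,7a-tetrahydro-1,3-benzodioxole-4,7-diol (C5/C8 cis-enediol; both hydroxyls trans to the dioxolane oxygens), via endoperoxide 7 (not isolated)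
Conditions: O2, tetraphenylporphyrin (cat.), visible light, CH2Cl2, −78 °C; then thiourea, MeOH (wet), −78 °C to rt
Reagents that add atoms: dioxygen, O=O
Why: [4+2] cycloaddition of singlet oxygen to the cyclohexadiene on the face away from the dioxolane, followed by thiourea reduction of the O–O bond, should give the cis-1,4-enediol with oxygen on C5 and C8; the two temporary carbinol centres are set by this anti approach and are removed in steps 8 and 9.

Step 7
Reactants: 8 (3aS,4R,7S,7aR)-2,2,3a-trimethyl-3a,4,7,7a-tetrahydro-1,3-benzodioxole-4,7-diol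
Product: 9 (3aS,4R,7S,7aR)-4-hydroxy-2,2,3a-trimethyl-3a,4,7,7a-tetrahydro-1,3-benzodioxol-7-yl methyl carbonate (carbonate on the C5 oxygen)
Conditions: ClCO2Me (1.05 equiv), pyridine, CH2Cl2, −40 °C
Reagents that add atoms: methyl chloroformate, COC(=O)Cl
Why: Site-selective acylation (carbonate formation) of the less hindered of two secondary allylic alcohols, since the C5 hydroxyl has a CH neighbour whereas the C8 hydroxyl sits next to the fully substituted C7 and cis to its methyl group.

Step 8
Reactants: 9 (3aS,4R,7S,7aR)-4-hydroxy-2,2,3a-trimethyl-3a,4,7,7a-tetrahydro-1,3-benzodioxol-7-yl methyl carbonate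
Product: 10 (3aR,7S,7aR)-2,2,3a-trimethyl-4-oxo-3a,4,7,7a-tetrahydro-1,3-benzodioxol-7-yl methyl carbonate (C8 enone with C5 carbonate)
Conditions: Dess–Martin periodinane, NaHCO3, CH2Cl2, 0 °C to rt
Reagents that add atoms: none
Why: Dess–Martin oxidation of the remaining allylic alcohol gives the C8 ketone under buffered, non-basic conditions that spare the allylic carbonate and the ketal.

Step 9
Reactants: 10 (3aR,7S,7aR)-2,2,3a-trimethyl-4-oxo-3a,4,7,7a-tetrahydro-1,3-benzodioxol-7-yl methyl carbonate
Product: 11 (3aR,7aR)-2,2,3a-trimethyl-7,7a-dihydro-1,3-benzodioxol-4(3aH)-one (enone with C8=O, C8a=C4a, C5H2)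
Conditions: Pd2(dba)3·CHCl3 (2.5 mol%), PBu3 (10 mol%), HCO2H, Et3N, THF, rt to 40 °C
Reagents that add atoms: none
Why: Tsuji–Trost-type allylic hydrogenolysis, in which zerovalent palladium ionises the C5–O carbonate, formate supplies hydride to the allyl complex and Et3N keeps the product as the conjugated enone, should remove the surplus C5 oxygen while the α-oxygenated C7 is left alone, as an electron-transfer reductant would not do.

Step 10
Reactants: 11 (3aR,7aR)-2,2,3a-trimethyl-7,7a-dihydro-1,3-benzodioxol-4(3aH)-one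
Product: 12 (3aR,7aR)-5-(hydroxymethyl)-2,2,3a-trimethyl-7,7a-dihydro-1,3-benzodioxol-4(3aH)-one (CH2OH on C8a)
Conditions: 37% aq. HCHO, DMAP (0.2 equiv), THF/H2O, rt
Reagents that add atoms: formaldehyde, C=O
Why: Morita–Baylis–Hillman hydroxymethylation of a cyclic enone at its α-carbon forms the C8a–C1 bond with the C1 oxygen already in place.

Step 11
Reactants: 12 (3aR,7aR)-5-(hydroxymethyl)-2,2,3a-trimethyl-7,7a-dihydro-1,3-benzodioxol-4(3aH)-one
Product: 13 (3aR,7aR)-5-[(tert-butyldiphenylsilyloxy)methyl]-2,2,3a-trimethyl-7,7a-dihydro-1,3-benzodioxol-4(3aH)-one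
Conditions: TBDPSCl, imidazole, DMF, rt
Reagents that add atoms: tert-butyldiphenylsilyl chloride, CC(C)(C)[Si](Cl)(c1ccccc1)c1ccccc1
Why: Silyl ether formation on the primary allylic alcohol with a group that survives the later oxidations and aqueous acid and is cleaved by fluoride at the end.

Step 12
Reactants: 13 (3aR,7aR)-5-[(tert-butyldiphenylsilyloxy)methyl]-2,2,3a-trimethyl-7,7a-dihydro-1,3-benzodioxol-4(3aH)-one
Product: 15 (3aR,7aR)-5-[(tert-butyldiphenylsilyloxy)methyl]-6-hydroxy-2,2,3a-trimethyl-tetrahydro-1,3-benzodioxol-4(3aH)-one (β-hydroxy ketone with OH on C4a; diastereomer mixture at C4a and C8a), via boronate 14 (not isolated)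
Conditions: B2pin2, CuCl (5 mol%), NaOtBu (10 mol%), Xantphos (5 mol%), MeOH (2 equiv), THF, rt; then 30% H2O2, pH 7 phosphate buffer, 0 °C
Reagents that add atoms: hydrogen peroxide, OO (the C4a oxygen of 15); bis(pinacolato)diboron, CC1(C)OB(OC1(C)C)B1OC(C)(C)C(C)(C)O1 (the boron of intermediate 14 only)
Why: Copper-catalysed conjugate borylation of the enone followed by oxidation of the C–B bond places oxygen on C4a regiospecifically; the configurations created at C4a and C8a do not matter because both carbons become sp2 again in steps 13 and 14.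

Step 13
Reactants: 15 (3aR,7aR)-5-[(tert-butyldiphenylsilyloxy)methyl]-6-hydroxy-2,2,3a-trimethyl-tetrahydro-1,3-benzodioxol-4(3aH)-one
Product: 16 (3aR,7aR)-5-[(tert-butyldiphenylsilyloxy)methyl]-2,2,3a-trimethyl-dihydro-1,3-benzodioxole-4,6(5H,7H)-dione (1,3-diketone at C8/C4a, largely enolised)
Conditions: Dess–Martin periodinane, CH2Cl2, rt; used without chromatography
Reagents that add atoms: none
Why: Dess–Martin oxidation of a β-hydroxy ketone is a standard route to the cyclic 1,3-diketone and avoids the basic conditions that could expel the silyloxy group.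

Step 14
Reactants: 16 (3aR,7aR)-5-[(tert-butyldiphenylsilyloxy)methyl]-2,2,3a-trimethyl-dihydro-1,3-benzodioxole-4,6(5H,7H)-dione
Product: 17 (3aR,7aR)-5-[(tert-butyldiphenylsilyloxy)methyl]-2,2,3a-trimethyl-4-oxo-3a,4,7,7a-tetrahydro-1,3-benzodioxol-6-yl trifluoromethanesulfonate (triflate on C4a, ketone at C8)
Conditions: Tf2O, 2,6-lutidine, CH2Cl2, −78 °C
Reagents that add atoms: trifluoromethanesulfonic anhydride, O=S(=O)(OS(=O)(=O)C(F)(F)F)C(F)(F)F
Why: Enol triflate formation from a cyclic 1,3-diketone should occur on the oxygen at C4a, which has a CH2 neighbour, in preference to the oxygen at C8, which is shielded by the fully substituted C7 and deactivated by its α-oxygen.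

Step 15
Reactants: 17 (3aR,7aR)-5-[(tert-butyldiphenylsilyloxy)methyl]-2,2,3a-trimethyl-4-oxo-3a,4,7,7a-tetrahydro-1,3-benzodioxol-6-yl trifluoromethanesulfonate
Product: 18 (4R,5R)-2-[(tert-butyldiphenylsilyloxy)methyl]-4,5-dihydroxy-4-methyl-3-oxocyclohex-1-en-1-yl trifluoromethanesulfonate (free C6/C7 diol)
Conditions: TFA/H2O (9:1), 0 °C
Reagents that add atoms: none
Why: Acid hydrolysis of the isopropylidene ketal frees the C6/C7 diol at the last point before the acid-sensitive oxirane enters; the vinyl triflate and the primary tert-butyldiphenylsilyl ether tolerate brief aqueous acid.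

Step 16
Reactants: 19 (E)-but-2-en-1-ol (crotyl alcohol)
Product: 20 [(2R,3R)-3-methyloxiran-2-yl]methanol
Conditions: Ti(OiPr)4 (5 mol%), diethyl D-(−)-tartrate (6 mol%), t-BuOOH, 4 Å molecular sieves, CH2Cl2, −20 °C
Reagents that add atoms: tert-butyl hydroperoxide, CC(C)(C)OO
Why: Sharpless asymmetric epoxidation of an (E)-allylic alcohol, in which the D-(−)-tartrate ligand directs oxygen to the alkene face that gives the (2R,3R)-epoxy alcohol and the trans geometry is carried into the oxirane.

Step 17
Reactants: 20 [(2R,3R)-3-methyloxiran-2-yl]methanol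
Product: 21 (2S,3R)-3-methyloxirane-2-carbaldehyde
Conditions: Dess–Martin periodinane, NaHCO3, CH2Cl2, 0 °C; filtered solution used directly
Reagents that add atoms: none
Why: Dess–Martin oxidation of the primary epoxy alcohol to the aldehyde under neutral conditions that neither open nor epimerise the oxirane (the C2 descriptor changes only through the priority of CHO).

Step 18
Reactants: 21 (2S,3R)-3-methyloxirane-2-carbaldehyde
Product: 22 (2R,3R)-2-ethynyl-3-methyloxirane
Conditions: dimethyl (1-diazo-2-oxopropyl)phosphonate, K2CO3, MeOH, 0 °C to rt; product kept as a solution in Et2O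
Reagents that add atoms: dimethyl (1-diazo-2-oxopropyl)phosphonate, COP(=O)(OC)C(=[N+]=[N-])C(C)=O
Why: Seyferth–Gilbert homologation in the Ohira–Bestmann variant converts the aldehyde into the terminal alkyne with one added carbon under carbonate/methanol conditions mild enough for an epoxy aldehyde.

Step 19
Reactants: 18 (4R,5R)-2-[(tert-butyldiphenylsilyloxy)methyl]-4,5-dihydroxy-4-methyl-3-oxocyclohex-1-en-1-yl trifluoromethanesulfonate; 22 (2R,3R)-2-ethynyl-3-methyloxirane
Product: 23 (5R,6R)-2-[(tert-butyldiphenylsilyloxy)methyl]-5,6-dihydroxy-6-methyl-3-{[(2R,3R)-3-methyloxiran-2-yl]ethynyl}cyclohex-2-en-1-one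
Conditions: Pd(PPh3)2Cl2 (5 mol%), CuI (10 mol%), iPr2NEt, THF, 0 °C to rt; 22 (1.5 equiv)
Reagents that add atoms: none
Why: Sonogashira coupling of a β-triflyloxy enone with a terminal alkyne forms the C4a–C4 bond; oxidative addition of zerovalent palladium to this vinylogous acyl triflate is fast at or below room temperature, which should let the coupling outrun attack on the propargylic oxirane.

Step 20
Reactants: 24 orsellinic acid (2,4-dihydroxy-6-methylbenzoic acid)
Product: 25 tert-butyldimethylsilyl 2,4-bis(tert-butyldimethylsilyloxy)-6-methylbenzoate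
Conditions: TBSCl (3.5 equiv), imidazole, DMF, rt to 40 °C
Reagents that add atoms: tert-butyldimethylsilyl chloride, CC(C)(C)[Si](C)(C)Cl
Why: Exhaustive silylation of both phenols and the carboxylic acid gives phenol protection that fluoride removes in the final step.

Step 21
Reactants: 25 tert-butyldimethylsilyl 2,4-bis(tert-butyldimethylsilyloxy)-6-methylbenzoate
Product: 26 2,4-bis(tert-butyldimethylsilyloxy)-6-methylbenzoyl chloride
Conditions: (COCl)2, DMF (cat.), CH2Cl2, 0 °C to rt; volatiles removed, used crude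
Reagents that add atoms: oxalyl chloride, O=C(Cl)C(Cl)=O
Why: Direct conversion of a silyl ester into the acid chloride with oxalyl chloride/DMF (Vilsmeier-type activation) proceeds under neutral conditions that keep the aryl silyl ethers.

Step 22
Reactants: 23 (5R,6R)-2-[(tert-butyldiphenylsilyloxy)methyl]-5,6-dihydroxy-6-methyl-3-{[(2R,3R)-3-methyloxiran-2-yl]ethynyl}cyclohex-2-en-1-one; 26 2,4-bis(tert-butyldimethylsilyloxy)-6-methylbenzoyl chloride
Product: 27 (1R,2R)-4-[(tert-butyldiphenylsilyloxy)methyl]-2-hydroxy-2-methyl-5-{[(2R,3R)-3-methyloxiran-2-yl]ethynyl}-3-oxocyclohex-4-en-1-yl 2,4-bis(tert-butyldimethylsilyloxy)-6-methylbenzoate (ester on the C6 oxygen)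
Conditions: pyridine, DMAP (0.2 equiv), CH2Cl2, 0 °C to rt
Reagents that add atoms: none
Why: DMAP-catalysed acylation with an acid chloride should esterify the secondary C6 hydroxyl with retention, because the C6–O bond is not touched, while the tertiary C7 hydroxyl next to the ketone is too hindered to react.

Step 23
Reactants: 27 (1R,2R)-4-[(tert-butyldiphenylsilyloxy)methyl]-2-hydroxy-2-methyl-5-{[(2R,3R)-3-methyloxiran-2-yl]ethynyl}-3-oxocyclohex-4-en-1-yl 2,4-bis(tert-butyldimethylsilyloxy)-6-methylbenzoate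
Product: 29 (6R,7R)-7-hydroxy-7-methyl-3-[(2S,3R)-3-methyloxiran-2-yl]-8-oxo-5,6,7,8-tetrahydro-1H-isochromen-6-yl 2,4-dihydroxy-6-methylbenzoate (CNP0323247.1), via desilylated ynenone 28 (not isolated)
Conditions: TBAF (4 equiv), AcOH (2 equiv), THF, 0 °C to rt
Reagents that add atoms: none
Why: Fluoride desilylation removes the three silyl groups and the freed C1 hydroxyl adds to C3 of the ynenone in a 6-endo-dig oxa-Michael (1,6-addition) that closes ring B, since conjugation with the C8 ketone makes C3 the electrophilic alkyne carbon and disfavours the 5-exo mode; no stereocentre is formed or touched and the acetic acid buffer tempers the basicity towards the C6 ester.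

## Compound list

1 | benzoic acid | OC(=O)c1ccccc1 | starting material
2 | (1S,2R)-1,2-dihydroxycyclohexa-3,5-diene-1-carboxylic acid | O[C@@H]1C=CC=C[C@@]1(O)C(=O)O | intermediate
3 | (3aS,7aR)-2,2-dimethyl-3a,7a-dihydro-1,3-benzodioxole-3a-carboxylic acid | CC1(C)O[C@@H]2C=CC=C[C@@]2(O1)C(=O)O | intermediate
4 | [(3aR,7aR)-2,2-dimethyl-3a,7a-dihydro-1,3-benzodioxol-3a-yl]methanol | CC1(C)O[C@@H]2C=CC=C[C@@]2(O1)CO | intermediate
5 | [(3aR,7aR)-2,2-dimethyl-3a,7a-dihydro-1,3-benzodioxol-3a-yl]methyl methanesulfonate | CC1(C)O[C@@H]2C=CC=C[C@@]2(O1)COS(C)(=O)=O | intermediate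
6 | (3aS,7aR)-2,2,3a-trimethyl-3a,7a-dihydro-1,3-benzodioxole | CC1(C)O[C@@H]2C=CC=C[C@@]2(O1)C | intermediate
7 | endoperoxide of 6 (2,2,3a-trimethyl-3a,4,7,7a-tetrahydro-4,7-epidioxy-1,3-benzodioxole, O–O bridge anti to the dioxolane oxygens) | O1[C@H]2C=C[C@@H](O1)[C@]3(C)OC(C)(C)O[C@H]23 | intermediate (not isolated)
8 | (3aS,4R,7S,7aR)-2,2,3a-trimethyl-3a,4,7,7a-tetrahydro-1,3-benzodioxole-4,7-diol | O[C@H]1C=C[C@@H](O)[C@]2(C)OC(C)(C)O[C@H]12 | intermediate
9 | (3aS,4R,7S,7aR)-4-hydroxy-2,2,3a-trimethyl-3a,4,7,7a-tetrahydro-1,3-benzodioxol-7-yl methyl carbonate | COC(=O)O[C@H]1C=C[C@@H](O)[C@]2(C)OC(C)(C)O[C@H]12 | intermediate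
10 | (3aR,7S,7aR)-2,2,3a-trimethyl-4-oxo-3a,4,7,7a-tetrahydro-1,3-benzodioxol-7-yl methyl carbonate | COC(=O)O[C@H]1C=CC(=O)[C@]2(C)OC(C)(C)O[C@H]12 | intermediate
11 | (3aR,7aR)-2,2,3a-trimethyl-7,7a-dihydro-1,3-benzodioxol-4(3aH)-one | C1C=CC(=O)[C@]2(C)OC(C)(C)O[C@H]12 | intermediate
12 | (3aR,7aR)-5-(hydroxymethyl)-2,2,3a-trimethyl-7,7a-dihydro-1,3-benzodioxol-4(3aH)-one | C1C=C(CO)C(=O)[C@]2(C)OC(C)(C)O[C@H]12 | intermediate
13 | (3aR,7aR)-5-[(tert-butyldiphenylsilyloxy)methyl]-2,2,3a-trimethyl-7,7a-dihydro-1,3-benzodioxol-4(3aH)-one | C1C=C(CO[Si](c3ccccc3)(c3ccccc3)C(C)(C)C)C(=O)[C@]2(C)OC(C)(C)O[C@H]12 | intermediate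
14 | β-boryl ketone: the 6-(4,4,5,5-tetramethyl-1,3,2-dioxaborolan-2-yl) adduct of 13 (boron on C4a, H on C8a; diastereomer mixture) | C1C(B3OC(C)(C)C(C)(C)O3)C(CO[Si](c4ccccc4)(c4ccccc4)C(C)(C)C)C(=O)[C@]2(C)OC(C)(C)O[C@H]12 | intermediate (not isolated)
15 | (3aR,7aR)-5-[(tert-butyldiphenylsilyloxy)methyl]-6-hydroxy-2,2,3a-trimethyl-tetrahydro-1,3-benzodioxol-4(3aH)-one (diastereomer mixture at C5/C6 of the benzodioxole) | C1C(O)C(CO[Si](c3ccccc3)(c3ccccc3)C(C)(C)C)C(=O)[C@]2(C)OC(C)(C)O[C@H]12 | intermediate
16 | (3aR,7aR)-5-[(tert-butyldiphenylsilyloxy)methyl]-2,2,3a-trimethyl-dihydro-1,3-benzodioxole-4,6(5H,7H)-dione (drawn as the diketo tautomer) | C1C(=O)C(CO[Si](c3ccccc3)(c3ccccc3)C(C)(C)C)C(=O)[C@]2(C)OC(C)(C)O[C@H]12 | intermediate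
17 | (3aR,7aR)-5-[(tert-butyldiphenylsilyloxy)methyl]-2,2,3a-trimethyl-4-oxo-3a,4,7,7a-tetrahydro-1,3-benzodioxol-6-yl trifluoromethanesulfonate | C1C(OS(=O)(=O)C(F)(F)F)=C(CO[Si](c3ccccc3)(c3ccccc3)C(C)(C)C)C(=O)[C@]2(C)OC(C)(C)O[C@H]12 | intermediate
18 | (4R,5R)-2-[(tert-butyldiphenylsilyloxy)methyl]-4,5-dihydroxy-4-methyl-3-oxocyclohex-1-en-1-yl trifluoromethanesulfonate | C1C(OS(=O)(=O)C(F)(F)F)=C(CO[Si](c2ccccc2)(c2ccccc2)C(C)(C)C)C(=O)[C@](C)(O)[C@@H]1O | intermediate
19 | (E)-but-2-en-1-ol (crotyl alcohol) | C/C=C/CO | starting material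
20 | [(2R,3R)-3-methyloxiran-2-yl]methanol | OC[C@H]1O[C@@H]1C | intermediate
21 | (2S,3R)-3-methyloxirane-2-carbaldehyde | O=C[C@H]1O[C@@H]1C | intermediate
22 | (2R,3R)-2-ethynyl-3-methyloxirane | C#C[C@H]1O[C@@H]1C | intermediate
23 | (5R,6R)-2-[(tert-butyldiphenylsilyloxy)methyl]-5,6-dihydroxy-6-methyl-3-{[(2R,3R)-3-methyloxiran-2-yl]ethynyl}cyclohex-2-en-1-one | C1C(C#C[C@H]2O[C@@H]2C)=C(CO[Si](c2ccccc2)(c2ccccc2)C(C)(C)C)C(=O)[C@](C)(O)[C@@H]1O | intermediate
24 | orsellinic acid (2,4-dihydroxy-6-methylbenzoic acid) | Cc1cc(O)cc(O)c1C(=O)O | starting material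
25 | tert-butyldimethylsilyl 2,4-bis(tert-butyldimethylsilyloxy)-6-methylbenzoate | Cc1cc(O[Si](C)(C)C(C)(C)C)cc(O[Si](C)(C)C(C)(C)C)c1C(=O)O[Si](C)(C)C(C)(C)C | intermediate
26 | 2,4-bis(tert-butyldimethylsilyloxy)-6-methylbenzoyl chloride | Cc1cc(O[Si](C)(C)C(C)(C)C)cc(O[Si](C)(C)C(C)(C)C)c1C(Cl)=O | intermediate
27 | (1R,2R)-4-[(tert-butyldiphenylsilyloxy)methyl]-2-hydroxy-2-methyl-5-{[(2R,3R)-3-methyloxiran-2-yl]ethynyl}-3-oxocyclohex-4-en-1-yl 2,4-bis(tert-butyldimethylsilyloxy)-6-methylbenzoate | C1C(C#C[C@H]2O[C@@H]2C)=C(CO[Si](c2ccccc2)(c2ccccc2)C(C)(C)C)C(=O)[C@](C)(O)[C@@H]1OC(=O)c1c(C)cc(O[Si](C)(C)C(C)(C)C)cc1O[Si](C)(C)C(C)(C)C | intermediate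
28 | (1R,2R)-2-hydroxy-4-(hydroxymethyl)-2-methyl-5-{[(2R,3R)-3-methyloxiran-2-yl]ethynyl}-3-oxocyclohex-4-en-1-yl 2,4-dihydroxy-6-methylbenzoate | C1C(C#C[C@H]2O[C@@H]2C)=C(CO)C(=O)[C@](C)(O)[C@@H]1OC(=O)c1c(C)cc(O)cc1O | intermediate (not isolated)
29 | (6R,7R)-7-hydroxy-7-methyl-3-[(2S,3R)-3-methyloxiran-2-yl]-8-oxo-5,6,7,8-tetrahydro-1H-isochromen-6-yl 2,4-dihydroxy-6-methylbenzoate (CNP0323247.1) | Cc1cc(O)cc(O)c1C(=O)O[C@@H]1CC2=C(COC([C@H]3O[C@@H]3C)=C2)C(=O)[C@]1(C)O | target

## Step count and risks

Total step count: 23. Longest linear sequence: 18 steps (steps 1–15, 19, 22, 23), from benzoic acid.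

Steps most likely to fail:

1. Step 19. Zerovalent palladium may insert into the propargylic C–O bond of the oxirane (allenylpalladium formation), and the low-boiling alkyne may be lost, before the cross-coupling is complete. Fallback: setting out from 18, the triflate would be coupled under the same Pd(PPh3)2Cl2/CuI conditions with (E)-pent-3-en-1-yne F1 (made from (E)-but-2-enal with the Ohira–Bestmann reagent), an alkyne without an oxirane, to give dienynone diol F2. The oxirane would then be made on the finished carbon skeleton by a Shi epoxidation of the (E)-propenyl group (D-fructose-derived ketone catalyst, Oxone (2KHSO5·KHSO4·K2SO4), K2CO3, MeCN/dimethoxymethane/H2O, 0 °C). By analogy with (E)-β-methylstyrene and (E)-enynes this should give the (2R,3R)-oxirane and leave the electron-poor tetrasubstituted enone alkene alone. The sequence returns to the route at 23.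

2. Step 23. Fluoride or the phenoxides it liberates may deprotonate C5 and expel the C6 orsellinate (vinylogous β-elimination) before ring B has closed, or the ring closure may stall at the open hydroxymethyl ynenone. Fallback: setting out from 23, TBAF/AcOH would remove only the tert-butyldiphenylsilyl group and close ring B while C6 still bears a free hydroxyl that cannot leave, giving pyran diol F3. Esterification of the secondary hydroxyl of F3 with 26 (pyridine, DMAP) would give bis-silyl ester F4. The two aryl silyl ethers would then be removed under nearly neutral conditions (Et3N·3HF, MeCN, 0 °C), arriving at 29.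

3. Step 7. The acylating agent may fail to discriminate between the two secondary allylic hydroxyls, or may acylate both. Fallback: setting out from 6, diimide (from dipotassium azodicarboxylate, KO2CN=NCO2K, and AcOH) would saturate the less hindered C5=C4a double bond to give cyclohexene F5. A Schenck ene reaction of F5 with singlet oxygen (O2, tetraphenylporphyrin, light), for which only the C4a hydrogens are available, would give allylic hydroperoxide F6 with oxygen on C8 and the double bond already at C8a=C4a. Acetic anhydride/pyridine/DMAP in the same flask would dehydrate F6 to the enone, rejoining the route at 11; the C5 oxygen, and with it the need to tell two alcohols apart, is avoided altogether.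

## Further compounds

F1 | step 19 | (E)-pent-3-en-1-yne | C/C=C/C#C
F2 | step 19 | (5R,6R)-2-[(tert-butyldiphenylsilyloxy)methyl]-5,6-dihydroxy-6-methyl-3-[(E)-pent-3-en-1-yn-1-yl]cyclohex-2-en-1-one | C1C(C#C/C=C/C)=C(CO[Si](c2ccccc2)(c2ccccc2)C(C)(C)C)C(=O)[C@](C)(O)[C@@H]1O
F3 | step 23 | (6R,7R)-6,7-dihydroxy-7-methyl-3-[(2S,3R)-3-methyloxiran-2-yl]-6,7-dihydro-1H-isochromen-8(5H)-one | O[C@@H]1CC2=C(COC([C@H]3O[C@@H]3C)=C2)C(=O)[C@]1(C)O
F4 | step 23 | (6R,7R)-7-hydroxy-7-methyl-3-[(2S,3R)-3-methyloxiran-2-yl]-8-oxo-5,6,7,8-tetrahydro-1H-isochromen-6-yl 2,4-bis(tert-butyldimethylsilyloxy)-6-methylbenzoate | Cc1cc(O[Si](C)(C)C(C)(C)C)cc(O[Si](C)(C)C(C)(C)C)c1C(=O)O[C@@H]1CC2=C(COC([C@H]3O[C@@H]3C)=C2)C(=O)[C@]1(C)O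
F5 | step 7 | (3aS,7aR)-2,2,3a-trimethyl-3a,6,7,7a-tetrahydro-1,3-benzodioxole | C1CC=C[C@]2(C)OC(C)(C)O[C@H]12
F6 | step 7 | (3aR,7aR)-4-hydroperoxy-2,2,3a-trimethyl-3a,4,7,7a-tetrahydro-1,3-benzodioxole (configuration at C4 not controlled) | C1C=CC(OO)[C@]2(C)OC(C)(C)O[C@H]12
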